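## Structural features

The target is a 1H-isochromen-6-one: a pyran (O2, C1, C8a, C4a, C4, C3) fused along C4a–C8a to a cyclohexenone (C4a, C5, C6, C7, C8, C8a). The side chain C9–C15 (methyls on C11 and C13, hydroxyl on C15) is joined to C3 through an (E,E)-diene. The chromophore is one linear push–pull system, O2–C3=C4–C4a=C5–C6=O, with chlorine on C5, its α-carbon. Three contiguous stereocentres lie on one edge of the carbocycle: C7 (R, tertiary carbinol with a methyl group, next to the C6 ketone), C8 (R, secondary carbinol) and C8a (S, the ring-fusion methine that carries C1). The C7 oxygen, the C8 oxygen and C1 are all on the same face; a fourth, isolated centre (C13, S) sits in the side chain. Fragile groups are the β-hydroxy ketone and α-ketol (retro-aldol, acyloin shift), the C8a–H bond (vinylogously acidic, with the C8 oxygen as a leaving group beside it), the acid-labile dienol ether and the triene. The real difficulty is to fix C8a relative to C8 although both neighbours of C8a on the other side end up trigonal, and to build the quaternary C7 carbinol with its oxygen cis to the C8 oxygen. The key step uses the cis relation between the C8 oxygen and C1 together with the sequence C8(O)–C8a–C4a–C4. This is the allylic carbinol, acrylate β-carbon, α-carbon and carboxyl carbon of shikimic acid, so a one-carbon unit tethered to the C8 oxygen can be delivered to C8a on the correct face.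

## Logic of the disconnections

30 ⇒ 29. The C5–Cl bond is cut first. C5 is the α-carbon of the doubly vinylogous ester and becomes the most nucleophilic carbon once the pyran is closed, so the halogen need not be carried through enolate and palladium chemistry. No skeletal simplification results, but a vinyl chloride is avoided in every earlier step. The forward step must chlorinate C5 in preference to C4 and to the side-chain diene, under near-neutral conditions.

29 ⇒ 28. The O2–C3 bond is cut. The enol ether is the formal adduct of the C1 hydroxyl across a C3≡C4 alkyne that is conjugated with the C4a=C5–C6=O enone, so C3 is the electrophilic δ-position. This opens the bicycle to a monocyclic cyclohexenone and confines the sensitive dienol ether to the last two steps. The forward step must close 6-endo at C3 rather than 5-exo at C4.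

28 ⇒ 27 ⇒ 25 (through 26). After the protecting groups are put back, the C7–CH3 bond is cut. C7 is the α′-position of the C6 ketone and already carries its oxygen, and the acetonide that ties O7 to O8 makes the C8 centre decide the face of alkylation. The quaternary carbinol is thereby traced to a secondary carbinol of known configuration. The forward step demands kinetic α′-deprotonation in preference to C8a–H, no expulsion of O8, and entry of the methyl group anti to O8.

25 ⇒ 23 (through 24) ⇒ 22 ⇒ 21. The C4a=C5 π bond and the C6 carbonyl are taken back to a saturated C6 carbinol, with the two primary hydroxyls masked in 22. C5 is the only methylene next to C6 and C4a–H is the only β-hydrogen on that side, so the unsaturation can be placed unambiguously. The gain is a fully saturated, configurationally robust carbocycle. The demands are enolisation toward C5 rather than C7 and selective silylation of primary over secondary hydroxyl.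

21 ⇒ 12 + 20. The C3–C9 bond (sp–sp2) is cut. This is the most convergent cut: it separates a carbocyclic core from a side chain of comparable size, each with its own stereocentres and none created at the junction. The forward coupling must keep the (E)-geometry of the iodoalkene and tolerate free hydroxyls.

12 ⇒ 11 ⇒ 10. The C3–C4 bond is cut, which removes C3 and returns C4 to a masked aldehyde (the hemiacetal of 11) and then to the lactone carbonyl of 10. C4 is thus the original carboxyl carbon, and the lactone protects C1–O and C4 together. The forward steps need a clean half-reduction and a one-carbon homologation that works on a hemiacetal; the C4a configuration is of no concern because it is erased later.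

10 ⇒ 8 (through 9). No skeletal bond is cut; the cis-acetonide on O7/O8 is exchanged for the trans-diacetal on O6/O7. This differentiates O6 (to be oxidised) from O7 (to be alkylated) without any selective protection. It demands that the cis-fused dioxolane, together with the fused lactone, is the thermodynamically preferred arrangement.

8 ⇒ 6 (through 7). The lactone C–O bond and the C1–O bond are cut, the latter to a C1–Si bond. This reveals the oxasilolane, in which silicon holds C1 and O8 together. The forward step needs an oxidative C–Si cleavage that leaves the ester alone.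

6 ⇒ 5. The C1–C8a bond is cut; this is the strategic bond. It turns the saturated ring back into a cyclohexene carboxylate whose only stereocentres come from the chiral pool. The forward step must deliver C1 to C8a on the face of O8, at the β-carbon and not the α-carbon of the ester.

5 ⇒ 3 + 4, then 3 ⇒ 2 ⇒ 1. The O–Si bond, the diacetal C–O bonds and the ester C–O bond are cut in turn. Only the trans-diol of 2 can be spanned by the diacetal, so the allylic hydroxyl is left free in one step and the chain ends at 1 and 4.

20 ⇒ 19 ⇒ 17 (through 18). The C9=C10 and C11=C12 double bonds are cut by two carbonyl olefinations. C9 comes from a one-carbon iodo-olefination and C10–C11 from a formyl-substituted phosphorane, which leaves a lactone whose carbonyl carbon is C12. Both olefinations must be E-selective and must not epimerise C13.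

17 ⇒ 15 (through 16) ⇒ 13 (through 14). The lactone C–O bond is cut and C15 is traced to the inner alkene carbon of an allyl group; then the C13–C14 bond is cut. The single side-chain stereocentre is thus set by auxiliary-controlled alkylation of a propionyl unit, which demands a chelated Z-enolate and entry of the electrophile anti to the benzyl group.

## Other disconnections considered

Alternative 1: The cut is made at C4a–C8a and O2–C1 in one step. In the forward direction a tertiary amine moves a β,γ-alkynyl ketone into an allenyl ketone, whose O2=C3–C4=C4a heterodiene adds across a tethered C8a=C1 enol ether to give cycloadduct A1.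
- In its favour: two rings and two bonds form at once, the side chain is already attached, and both C3=C4 and C4a=C5 appear in their final positions, so neither a late coupling nor a cycloisomerisation is needed. On convergence and ring-forming economy it is the better plan.
- Against it here: the open-chain substrate must already carry C6, C7 (quaternary) and C8, made by asymmetric synthesis rather than taken from the chiral pool. The C8a configuration depends on the facial and endo/exo preference of a flexible tether, guided only by the C8 centre. C1 arrives as a methyl acetal that must be reduced next to the acid-labile dienol ether, and C6 arrives as a silyl ether that still has to be oxidised. Allenyl ketones are also prone to conjugate addition under the amine.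
- Comparison: control at C8a is less certain than in the chosen plan, where a five-membered ring enforces it. The endgame from A1 (about five operations) is shorter than the sixteen steps that follow 6, but the stereochemical work is moved into the precursor, so the overall count is not clearly lower. The final C5 chlorination is common to both (equal).

Alternative 2: The cut is made at C4a–C5 and C8–C8a. A thermal endo Diels–Alder reaction joins an α,β-unsaturated δ-lactone (C8a=C4a, C1 as the lactone carbonyl, C3 saturated and bearing the dienyl chain) with a 1,2,3-trioxygenated butadiene to give A2.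
- In its favour: the carbocycle and all three ring oxygens (C6, C7, C8) come from one step and two simple partners. The regiochemistry follows from diene polarisation, and the endo rule places the C8 oxygen cis to C1, the relation that the chosen plan gets from its tether (equal on that point).
- Against it here: an unsaturated lactone is a sluggish dienophile, while the oxygenated diene is heat- and acid-sensitive and the side-chain diene could itself react as a diene. The absolute configuration must be relayed from a C3 centre that is remote from C8a and absent from the target. A2 has the wrong oxidation level at C1 (lactone instead of methylene) and at C3 (saturated instead of enol ether), lacks the C7 methyl and lacks the C4a=C5 bond.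
- Comparison: it is the better plan for convergent assembly of the carbocycle. It is equal in needing an α-methylation at C7 of the kind used in step 17, but without the acetonide that controls it there. It is weaker in redox economy and in the number of corrections after the cycloaddition.

Alternative 3: The cut is made at C6–C7. A triazolium-derived carbene with an amidine base turns the C6 aldehyde into an acyl anion equivalent, which adds to the tethered C7 methyl ketone and gives A3, the bis-silyl ether of the 5-deschloro compound.
- In its favour: the carbocycle, the C6 ketone and the C7 tertiary carbinol are formed together, with no enolate alkylation and no protecting-group exchange. Only chlorination and desilylation remain, so after its key step this is the shortest of the four plans and better than the chosen one.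
- Against it here: the aldehyde is the terminus of a donor-substituted dienal, a poor electrophile whose extended Breslow intermediate can react at C4a or be diverted by protonation. The exocyclic C4a=C5 bond must hold the formyl group toward C8a. The C7 configuration rests on 1,2-induction from the C8 silyl ether alone. The amidine meets an acidic C8a–H with a β-silyloxy leaving group. The monocyclic pyran substrate, with C8 and C8a already set, needs its own stereoselective synthesis.
- Comparison: stereocontrol at C7 and C8a is less enforced than by the ring-fusion constraints of the chosen plan. The final chlorination is the same problem in both (equal). The step count after the key step favours the alternative; the count before it is open.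

Key step: step 4

Remark on locants: intermediates from 1 are described with the locants of the target; shikimate C1, C2, C3, C4, C5, C6 and the carboxyl carbon become C4a, C8a, C8, C7, C6, C5 and C4. "Lower face" means the face of the carbocycle that carries the C8 oxygen.

Assumption: hydrogen transfer to the C4a radical in step 4 is taken to occur anti to the new oxasilolane, so 6–12 and 21–23 are drawn with the C4a substituent on the lower face. The C4a epimer would follow the same steps, because C4a becomes trigonal in step 16.

## Steps

Step 1
Reactants: 1 shikimic acid, (3R,4S,5R)-3,4,5-trihydroxycyclohex-1-ene-1-carboxylic acid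
Product: 2 methyl shikimate, methyl (3R,4S,5R)-3,4,5-trihydroxycyclohex-1-ene-1-carboxylate
Conditions: MeOH, CSA (cat.), reflux
Reagents that add atoms: methanol (CO)
Why: Fischer esterification; no stereocentre is touched and the allylic triol is stable to catalytic sulfonic acid in methanol.

Step 2
Reactants: 2 methyl shikimate
Product: 3 methyl 4,5-O-[(2S,3S)-2,3-dimethoxybutane-2,3-diyl]shikimate (trans-diol diacetal; allylic 3-OH free)
Conditions: butane-2,3-dione, HC(OMe)3, CSA (cat.), MeOH, reflux
Reagents that add atoms: butane-2,3-dione (CC(=O)C(C)=O); methanol (CO)
Why: Butane-2,3-diacetal formation is selective for trans-diequatorial 1,2-diols, because only that pair can span the trans-fused dioxane with both methoxy groups axial (double anomeric stabilisation). The cis-disposed allylic hydroxyl therefore stays free and the acetal centres are set under thermodynamic control.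

Step 3
Reactants: 3 diacetal-protected methyl shikimate; 4 (bromomethyl)chlorodimethylsilane
Product: 5 methyl 3-O-[(bromomethyl)dimethylsilyl]-4,5-O-[(2S,3S)-2,3-dimethoxybutane-2,3-diyl]shikimate
Conditions: Et3N, DMAP (cat.), CH2Cl2, 0 °C; non-aqueous work-up, used at once
Reagents that add atoms: none
Why: O-silylation of a secondary allylic alcohol with a chlorosilane and amine base; the hydrolytically labile silyl ether is not chromatographed.

Step 4
Reactants: 5 (bromomethyl)dimethylsilyl ether
Product: 6 cis-fused oxasilolane ester (new C1–C8a bond; ring O8–SiMe2–C1–C8a–C8; C4a–CO2Me, O8 and C1 on the lower face; O6/O7 diacetal kept)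
Conditions: Bu3SnH (1.3 equiv), AIBN (0.15 equiv), PhH, 80 °C, slow addition, high dilution
Reagents that add atoms: none
Why: Tributyltin radical abstracts bromine from 5, the nucleophilic α-silyl radical adds to C8a (the β-carbon of the unsaturated ester), and the ester-stabilised C4a radical takes hydrogen from the stannane and carries the chain. The closest known reaction type is the silicon-tethered radical cyclisation of (bromomethyl)dimethylsilyl ethers of allylic alcohols, used as a hydroxymethyl delivery together with Tamao oxidation. The one ring closed is the oxasilolane (O8–Si–C1–C8a–C8), in the 5-exo-trig mode. C8a is controlled by the tether: a five-membered ring can only be cis-fused, so C1 arrives on the face of the C8 oxygen. C4a is set by hydrogen transfer anti to the new ring and is not needed later. The step needs 5-exo over 6-endo closure, which the polarity match (nucleophilic radical, electron-poor β-carbon) and the stabilised α-ester radical secure. It also needs ring closure to outrun direct reduction, which slow addition of the stannane and the pseudoaxial C8–O bond, held by the trans-fused diacetal, should favour. The diacetal and the ester are inert to stannyl radicals.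

Step 5
Reactants: 6 oxasilolane ester
Product: 8 cis-fused γ-lactone (C1–O–C4=O; C8–OH free; O6/O7 diacetal kept), via diol ester 7 (not isolated)
Conditions: H2O2 (30% aq.), KF, KHCO3, THF/MeOH, rt; then CSA (cat.), PhMe, rt
Reagents that add atoms: hydrogen peroxide (OO)
Why: Tamao oxidation converts the C1–Si bond of the alkoxysilane into C1–OH (no stereocentre at C1), and the γ-hydroxy ester then lactonises under acid catalysis. The fused lactone through the primary hydroxyl is expected in preference to the bridged lactone through O8.

Step 6
Reactants: 8 lactone diacetal
Product: 10 γ-lactone 7,8-acetonide (cis-dioxolane on O7/O8; C6–OH free on the upper face), via trihydroxy lactone 9 (not isolated)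
Conditions: TFA/H2O (9:1), 0 °C to rt; evaporate; then 2,2-dimethoxypropane, CSA (cat.), acetone, rt
Reagents that add atoms: 2,2-dimethoxypropane (COC(C)(C)OC)
Why: Acetal hydrolysis followed by thermodynamic acetonide formation, as on shikimate and quinide triols. The cis pair O7/O8 forms the cis-fused dioxolane, and with the fused lactone this ties up the most hydroxyls with the least strain, leaving only O6–H free.

Step 7
Reactants: 10 lactone acetonide
Product: 11 lactol (C4 hemiacetal, both anomers; 7,8-acetonide; C6–OH free)
Conditions: DIBAL (2.5 equiv), CH2Cl2, −78 °C; Rochelle salt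
Reagents that add atoms: none
Why: DIBAL half-reduction of a γ-lactone; the tetrahedral aluminate is stable at −78 °C and the first equivalent is consumed by the free hydroxyl.

Step 8
Reactants: 11 lactol
Product: 12 C4a-ethynyl diol (C4≡C3H on C4a; C1–OH and C6–OH free; 7,8-acetonide)
Conditions: dimethyl (1-diazo-2-oxopropyl)phosphonate, K2CO3, MeOH, 0 °C to rt
Reagents that add atoms: dimethyl (1-diazo-2-oxopropyl)phosphonate (COP(=O)(OC)C(=[N+]=[N-])C(C)=O)
Why: Seyferth–Gilbert homologation with the Ohira–Bestmann reagent acts on the open hydroxy-aldehyde form of the lactol and adds C3 as the alkyne terminus. Any epimerisation at C4a is without consequence.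

Step 9
Reactants: 13 (R)-4-benzyl-3-propanoyl-1,3-oxazolidin-2-one
Product: 15 (R)-4-benzyl-3-[(S)-2-methylpent-4-enoyl]-1,3-oxazolidin-2-one, via sodium enolate 14 (not isolated)
Conditions: NaHMDS, THF, −78 °C; allyl iodide, −78 to −45 °C
Reagents that add atoms: allyl iodide (C=CCI)
Why: Evans asymmetric alkylation: the chelated Z-enolate is attacked by the allyl halide on the face opposite the benzyl group, which sets the (S)-centre that becomes C13.

Step 10
Reactants: 15 allylated imide
Product: 17 (S)-3-methyloxolan-2-one, via hydroxy imide 16 (not isolated)
Conditions: O3, CH2Cl2/MeOH, −78 °C; NaBH4, −78 to 0 °C; aq. HCl, rt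
Reagents that add atoms: ozone ([O-][O+]=O)
Why: Ozonolysis with reductive borohydride work-up gives the γ-hydroxy imide, which lactonises with release of the auxiliary. The α-stereocentre is not enolised under these conditions.

Step 11
Reactants: 17 (S)-3-methyloxolan-2-one
Product: 19 (2E,4S)-6-hydroxy-2,4-dimethylhex-2-enal, via lactol 18 (not isolated)
Conditions: DIBAL, CH2Cl2, −78 °C; Rochelle salt; then Ph3P=C(CH3)CHO, PhMe, 90 °C
Reagents that add atoms: 2-(triphenyl-λ5-phosphanylidene)propanal (CC(C=O)=P(c1ccccc1)(c1ccccc1)c1ccccc1)
Why: Half-reduction to the lactol, then Wittig olefination of its open aldehyde form with a stabilised formyl ylide, which should give the (E)-trisubstituted enal. The weakly basic ylide should leave C13 (C4 of 19) untouched.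

Step 12
Reactants: 19 hydroxy enal
Product: 20 (3S,4E,6E)-7-iodo-3,5-dimethylhepta-4,6-dien-1-ol
Conditions: CrCl2 (6 equiv), CHI3 (2 equiv), THF, 0 °C to rt, dark
Reagents that add atoms: iodoform (IC(I)I)
Why: Takai olefination: the gem-dichromium species from iodoform and divalent chromium converts the aldehyde into the (E)-iodoalkene; excess reagent accommodates the free hydroxyl.

Step 13
Reactants: 12 C4a-ethynyl diol; 20 dienyl iodide
Product: 21 dienyne triol (C4≡C3–C9=C10–C11(CH3)=C12–C13 chain on C4a; C1–OH, C6–OH and C15–OH free; 7,8-acetonide)
Conditions: Pd(PPh3)4 (5 mol%), CuI (10 mol%), Et3N, THF, rt, degassed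
Reagents that add atoms: none
Why: Sonogashira coupling of a terminal alkyne with an (E)-iodoalkene on zerovalent palladium proceeds with retention of alkene geometry and tolerates free hydroxyls.

Step 14
Reactants: 21 dienyne triol
Product: 22 C1,C15-bis(tert-butyldimethylsilyl) ether of 21 (C6–OH free)
Conditions: TBSCl (2.2 equiv), imidazole, CH2Cl2, 0 °C
Reagents that add atoms: tert-butyldimethylsilyl chloride (CC(C)(C)[Si](C)(C)Cl)
Why: Silylation with a bulky chlorosilane at low temperature is selective for the two primary hydroxyls over the secondary C6 hydroxyl flanked by the acetonide.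

Step 15
Reactants: 22 bis-silyl ether
Product: 23 C6 ketone of 22
Conditions: Dess–Martin periodinane, NaHCO3, CH2Cl2, 0 °C to rt
Reagents that add atoms: none
Why: Dess–Martin oxidation of a secondary alcohol under buffered, non-basic conditions, so the β-oxygen at C8 is not eliminated and C7 is not epimerised.

Step 16
Reactants: 23 C6 ketone
Product: 25 ynenone (C4a=C5–C6=O conjugated with C4≡C3; 7,8-acetonide; bis-silyl ether), via lithium enolate 24 (not isolated)
Conditions: LDA (1.1 equiv), THF, −78 °C; then PhS(Cl)=NtBu, −78 °C
Reagents that add atoms: none
Why: Mukaiyama dehydrogenation: kinetic deprotonation takes place at the C5 methylene rather than at the oxygen-bearing C7, the enolate is sulfenylated by the sulfinimidoyl chloride, and syn-elimination with C4a–H gives the enone. C4a becomes trigonal, so its earlier configuration no longer matters.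

Step 17
Reactants: 25 ynenone
Product: 27 (7R)-7-methyl ynenone (C7 bearing CH3 on the upper face and O7 on the lower face; 7,8-acetonide; bis-silyl ether), via lithium dienolate 26 (not isolated)
Conditions: LDA (1.2 equiv), THF, −78 °C; MeI, DMPU, −78 to −40 °C
Reagents that add atoms: iodomethane (CI)
Why: α′-Alkylation of a cross-conjugated ketone enolate: C7 is the only α-carbon left with a hydrogen. The methyl group enters anti to O8 because the enolate carbon belongs to a dioxolane that must stay cis-fused (this is also the axial trajectory), which sets C7. The C8–O bond lies close to the nodal plane of the enolate, which should slow β-elimination at low temperature.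

Step 18
Reactants: 27 methylated ynenone
Product: 28 tetraol ynenone (C1–OH, C7–OH, C8–OH and C15–OH free)
Conditions: TFA/H2O/THF, 0 °C to rt
Reagents that add atoms: none
Why: Acid hydrolysis removes the acetonide and both primary silyl ethers in one operation. The diene is deactivated toward protonation by the ynenone, and no enol ether is yet present.

Step 19
Reactants: 28 tetraol ynenone
Product: 29 5-deschloro target, (7R,8R,8aS)-7,8-dihydroxy-3-[(1E,3E,5S)-7-hydroxy-3,5-dimethylhepta-1,3-dien-1-yl]-7-methyl-1,7,8,8a-tetrahydro-6H-isochromen-6-one
Conditions: Ph3PAuNTf2 (5 mol%), THF, rt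
Reagents that add atoms: none
Why: Gold-catalysed 6-endo-dig hydroalkoxylation (alkynol cycloisomerisation): the C1 hydroxyl attacks C3, the δ-carbon of the ynenone and the alkyne carbon next to the diene, and protodeauration gives the conjugated dienol ether. The C7 and C8 hydroxyls could only close onto bridgehead-alkene bicycles and should not compete.

Step 20
Reactants: 29 5-deschloro compound
Product: 30 target, (7R,8R,8aS)-5-chloro-7,8-dihydroxy-3-[(1E,3E,5S)-7-hydroxy-3,5-dimethylhepta-1,3-dien-1-yl]-7-methyl-1,7,8,8a-tetrahydro-6H-isochromen-6-one
Conditions: NCS (1.05 equiv), MeCN, −20 to 0 °C, dark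
Reagents that add atoms: N-chlorosuccinimide (O=C1CCC(=O)N1Cl)
Why: Electrophilic α-chlorination of a vinylogous ester: C5 carries the highest electron density of the O2–C3=C4–C4a=C5–C6=O system, and loss of H5 restores conjugation. No stereocentre is involved and the hydroxyls are inert to the reagent.

## Compound list

1 | shikimic acid | OC(=O)C1=C[C@@H](O)[C@@H](O)[C@H](O)C1 | starting material
2 | methyl shikimate | COC(=O)C1=C[C@@H](O)[C@@H](O)[C@H](O)C1 | intermediate
3 | methyl 4,5-O-[(2S,3S)-2,3-dimethoxybutane-2,3-diyl]shikimate | COC(=O)C1=C[C@@H](O)[C@H]2O[C@](C)(OC)[C@@](C)(OC)O[C@@H]2C1 | intermediate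
4 | (bromomethyl)chlorodimethylsilane | C[Si](C)(Cl)CBr | starting material
5 | methyl 3-O-[(bromomethyl)dimethylsilyl]-4,5-O-[(2S,3S)-2,3-dimethoxybutane-2,3-diyl]shikimate | COC(=O)C1=C[C@@H](O[Si](C)(C)CBr)[C@H]2O[C@](C)(OC)[C@@](C)(OC)O[C@@H]2C1 | intermediate
6 | cis-fused oxasilolane ester (O6/O7 diacetal) | COC(=O)[C@@H]1C[C@H]3O[C@](C)(OC)[C@@](C)(OC)O[C@@H]3[C@@H]2O[Si](C)(C)C[C@H]12 | intermediate
7 | C1,C8-diol methyl ester (O6/O7 diacetal) | COC(=O)[C@@H]1C[C@H]2O[C@](C)(OC)[C@@](C)(OC)O[C@@H]2[C@H](O)[C@@H]1CO | intermediate
8 | cis-fused γ-lactone, C8–OH free, O6/O7 diacetal | O=C1OC[C@H]2[C@@H](O)[C@H]3O[C@](C)(OC)[C@@](C)(OC)O[C@@H]3C[C@@H]12 | intermediate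
9 | trihydroxy γ-lactone | O=C1OC[C@H]2[C@@H](O)[C@@H](O)[C@H](O)C[C@@H]12 | intermediate
10 | γ-lactone 7,8-acetonide, C6–OH free | O=C1OC[C@H]2[C@H]3OC(C)(C)O[C@H]3[C@H](O)C[C@@H]12 | intermediate
11 | lactol 7,8-acetonide, C6–OH free | OC1OC[C@H]2[C@H]3OC(C)(C)O[C@H]3[C@H](O)C[C@@H]12 | intermediate
12 | C4a-ethynyl diol 7,8-acetonide | C#C[C@@H]1C[C@@H](O)[C@@H]2OC(C)(C)O[C@@H]2[C@@H]1CO | intermediate
13 | (R)-4-benzyl-3-propanoyl-1,3-oxazolidin-2-one | CCC(=O)N1C(=O)OC[C@H]1Cc1ccccc1 | starting material
14 | sodium (Z)-enolate of 13 | C/C=C(\O[Na])N1C(=O)OC[C@H]1Cc1ccccc1 | intermediate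
15 | (R)-4-benzyl-3-[(S)-2-methylpent-4-enoyl]-1,3-oxazolidin-2-one | C=CC[C@H](C)C(=O)N1C(=O)OC[C@H]1Cc1ccccc1 | intermediate
16 | (R)-4-benzyl-3-[(S)-4-hydroxy-2-methylbutanoyl]-1,3-oxazolidin-2-one | OCC[C@H](C)C(=O)N1C(=O)OC[C@H]1Cc1ccccc1 | intermediate
17 | (S)-3-methyloxolan-2-one | C[C@H]1CCOC1=O | intermediate
18 | (3S)-3-methyloxolan-2-ol (both anomers) | C[C@H]1CCOC1O | intermediate
19 | (2E,4S)-6-hydroxy-2,4-dimethylhex-2-enal | O=C/C(C)=C/[C@@H](C)CCO | intermediate
20 | (3S,4E,6E)-7-iodo-3,5-dimethylhepta-4,6-dien-1-ol | I/C=C/C(C)=C/[C@@H](C)CCO | intermediate
21 | dienyne triol 7,8-acetonide | CC(/C=C/C#C[C@@H]1C[C@@H](O)[C@@H]2OC(C)(C)O[C@@H]2[C@@H]1CO)=C\[C@@H](C)CCO | intermediate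
22 | C1,C15-bis(tert-butyldimethylsilyl) ether of 21 | CC(/C=C/C#C[C@@H]1C[C@@H](O)[C@@H]2OC(C)(C)O[C@@H]2[C@@H]1CO[Si](C)(C)C(C)(C)C)=C\[C@@H](C)CCO[Si](C)(C)C(C)(C)C | intermediate
23 | C6 ketone of 22 | CC(/C=C/C#C[C@@H]1CC(=O)[C@@H]2OC(C)(C)O[C@@H]2[C@@H]1CO[Si](C)(C)C(C)(C)C)=C\[C@@H](C)CCO[Si](C)(C)C(C)(C)C | intermediate
24 | lithium C5=C6 enolate of 23 | CC(/C=C/C#C[C@@H]1C=C(O[Li])[C@@H]2OC(C)(C)O[C@@H]2[C@@H]1CO[Si](C)(C)C(C)(C)C)=C\[C@@H](C)CCO[Si](C)(C)C(C)(C)C | intermediate
25 | ynenone 7,8-acetonide bis-silyl ether | CC(/C=C/C#CC1=CC(=O)[C@@H]2OC(C)(C)O[C@@H]2[C@@H]1CO[Si](C)(C)C(C)(C)C)=C\[C@@H](C)CCO[Si](C)(C)C(C)(C)C | intermediate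
26 | lithium C6=C7 dienolate of 25 | CC(/C=C/C#CC1=CC(O[Li])=C2OC(C)(C)O[C@@H]2[C@@H]1CO[Si](C)(C)C(C)(C)C)=C\[C@@H](C)CCO[Si](C)(C)C(C)(C)C | intermediate
27 | (7R)-7-methyl ynenone 7,8-acetonide bis-silyl ether | CC(/C=C/C#CC1=CC(=O)[C@]2(C)OC(C)(C)O[C@@H]2[C@@H]1CO[Si](C)(C)C(C)(C)C)=C\[C@@H](C)CCO[Si](C)(C)C(C)(C)C | intermediate
28 | tetraol ynenone | CC(/C=C/C#CC1=CC(=O)[C@](C)(O)[C@H](O)[C@@H]1CO)=C\[C@@H](C)CCO | intermediate
29 | 5-deschloro target | CC(/C=C/C1=CC2=CC(=O)[C@](C)(O)[C@H](O)[C@@H]2CO1)=C\[C@@H](C)CCO | intermediate
30 | (7R,8R,8aS)-5-chloro-7,8-dihydroxy-3-[(1E,3E,5S)-7-hydroxy-3,5-dimethylhepta-1,3-dien-1-yl]-7-methyl-1,7,8,8a-tetrahydro-6H-isochromen-6-one | CC(/C=C/C1=CC2=C(Cl)C(=O)[C@](C)(O)[C@H](O)[C@@H]2CO1)=C\[C@@H](C)CCO | target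

## Step count and least certain steps

Total step count: 20 (16 on the main line, 4 on the side-chain branch). Longest linear sequence: 16 steps (steps 1–8 and 13–20, from 1).

Step 4 (key step). The most likely failure is hydrogen transfer from the stannane to the open-chain silylmethyl radical before ring closure, or leakage into 6-endo closure, because the long Si–C and Si–O bonds loosen the transition state. The fallback sets out from 5 and returns at 6. It replaces the chain reduction by a stoichiometric radical–polar crossover with SmI2 (divalent samarium), HMPA and tert-butanol in THF. The radical from carbon–bromine reduction closes onto C8a, the C4a radical is reduced to a samarium enolate and protonated, and no hydrogen-atom donor is present to intercept the uncyclised radical. No new compound is made.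

Step 17. The most likely failure is deprotonation at C8a (the γ-position of the ynenone) instead of C7, followed by loss of the C8 oxygen and aromatisation, or expulsion of O8 from the C7 enolate on warming. The fallback sets out from 23 and returns at 27, bypassing steps 16 and 17.
- Ketone 23 is sulfinylated at C5 (LDA, 2.2 equiv; methyl benzenesulfinate) to give the 5-(phenylsulfinyl) ketone F1.
- Its dianion (LDA, 2.2 equiv, −78 °C) is methylated at the more basic α′-carbon C7, under the same acetonide control, to give the 7-methyl-5-(phenylsulfinyl) ketone F2.
- Thermal syn-elimination of the sulfoxide (PhMe, NaHCO3, 90 °C) forms C4a=C5 and gives 27.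
The methylation is thus done before any enone, and its acidic γ-hydrogen, exists.

Step 19. The most likely failure is closure at C4 (5-exo) instead of C3, or gold-promoted decomposition of the polyol. The fallback sets out from 28 and returns at 29. Pyrrolidine adds in conjugate fashion to C3, where an external nucleophile is directed unambiguously by the ynenone, to give the C3-pyrrolidinyl dienaminone F3. Aqueous acetic acid then exchanges the amine for the C1 hydroxyl (hydrolysis to the C3 ketone and cyclodehydration) to give 29.

Step 20. The most likely failure is chlorination at C4 or on the side-chain diene, or over-chlorination, since several π-nucleophiles are present. The fallback sets out from 23 and returns at 30.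
- The lithium enolate of 23 is chlorinated with NCS at C5, the only enolisable methylene, to give the 5-chloro ketone F4.
- Dehydrogenation as in step 16 gives the 5-chloro ynenone F5.
- Methylation as in step 17 gives the 5-chloro-7-methyl ynenone F6.
- Hydrolysis as in step 18 gives the 5-chloro tetraol F7.
- Cycloisomerisation as in step 19 gives 30.
The halogen is thus placed by enolate chemistry before the competing π-systems are activated.

Step 11. The most likely failure is slow olefination of the lactol by the weakly nucleophilic formyl ylide, with conjugate addition of the free hydroxyl to the enal on prolonged heating. The fallback sets out from 17 (through 18) and returns at 19. The lactol is olefinated with Ph3P=C(CH3)CO2Et to give ethyl (2E,4S)-6-hydroxy-2,4-dimethylhex-2-enoate F8. DIBAL reduction gives (2E,4S)-2,4-dimethylhex-2-ene-1,6-diol F9, and MnO2 oxidises only the allylic hydroxyl to give 19.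

## Further compounds

F0 | step 4 | none | none
F1 | step 17 | 5-(phenylsulfinyl) derivative of ketone 23 (C5 and sulfur epimers) | CC(/C=C/C#C[C@@H]1C(S(=O)c3ccccc3)C(=O)[C@@H]2OC(C)(C)O[C@@H]2[C@@H]1CO[Si](C)(C)C(C)(C)C)=C\[C@@H](C)CCO[Si](C)(C)C(C)(C)C
F2 | step 17 | (7R)-7-methyl-5-(phenylsulfinyl) ketone | CC(/C=C/C#C[C@@H]1C(S(=O)c3ccccc3)C(=O)[C@]2(C)OC(C)(C)O[C@@H]2[C@@H]1CO[Si](C)(C)C(C)(C)C)=C\[C@@H](C)CCO[Si](C)(C)C(C)(C)C
F3 | step 19 | C3-(pyrrolidin-1-yl) dienaminone from 28 | CC(/C=C/C(=CC2=CC(=O)[C@](C)(O)[C@H](O)[C@@H]2CO)N1CCCC1)=C\[C@@H](C)CCO
F4 | step 20 | 5-chloro derivative of ketone 23 (C5 epimers) | CC(/C=C/C#C[C@@H]1C(Cl)C(=O)[C@@H]2OC(C)(C)O[C@@H]2[C@@H]1CO[Si](C)(C)C(C)(C)C)=C\[C@@H](C)CCO[Si](C)(C)C(C)(C)C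
F5 | step 20 | 5-chloro ynenone 7,8-acetonide bis-silyl ether | CC(/C=C/C#CC1=C(Cl)C(=O)[C@@H]2OC(C)(C)O[C@@H]2[C@@H]1CO[Si](C)(C)C(C)(C)C)=C\[C@@H](C)CCO[Si](C)(C)C(C)(C)C
F6 | step 20 | (7R)-5-chloro-7-methyl ynenone 7,8-acetonide bis-silyl ether | CC(/C=C/C#CC1=C(Cl)C(=O)[C@]2(C)OC(C)(C)O[C@@H]2[C@@H]1CO[Si](C)(C)C(C)(C)C)=C\[C@@H](C)CCO[Si](C)(C)C(C)(C)C
F7 | step 20 | 5-chloro tetraol ynenone | CC(/C=C/C#CC1=C(Cl)C(=O)[C@](C)(O)[C@H](O)[C@@H]1CO)=C\[C@@H](C)CCO
F8 | step 11 | ethyl (2E,4S)-6-hydroxy-2,4-dimethylhex-2-enoate | CCOC(=O)/C(C)=C/[C@@H](C)CCO
F9 | step 11 | (2E,4S)-2,4-dimethylhex-2-ene-1,6-diol | OC/C(C)=C/[C@@H](C)CCO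
A1 | alternative 1 | hetero-Diels–Alder adduct: 1-methoxy-6-(tert-butyldimethylsilyloxy)-7,8-O-isopropylidene isochromene with the O-silylated side chain | CC(/C=C/C1=CC2=C[C@@H](O[Si](C)(C)C(C)(C)C)[C@]3(C)OC(C)(C)O[C@@H]3[C@@H]2[C@H](OC)O1)=C\[C@@H](C)CCO[Si](C)(C)C(C)(C)C
A2 | alternative 2 | Diels–Alder adduct: cis-fused bicyclic δ-lactone with C6 trimethylsilyl enol ether, C7 methoxymethoxy, C8 silyloxy and C3 dienyl groups | O=C1O[C@@H](/C=C/C(C)=C/[C@@H](C)CCO[Si](C)(C)C(C)(C)C)C[C@@H]2CC(O[Si](C)(C)C)=C(OCOC)[C@H](O[Si](C)(C)C(C)(C)C)[C@H]12
A3 | alternative 3 | benzoin product: C8,C15-bis(tert-butyldimethylsilyl) ether of the 5-deschloro target | CC(/C=C/C1=CC2=CC(=O)[C@](C)(O)[C@H](O[Si](C)(C)C(C)(C)C)[C@@H]2CO1)=C\[C@@H](C)CCO[Si](C)(C)C(C)(C)C
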